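**Retrosynthetic overview**
1. The target comes from its bis-silyl ether; the α-methylene lactone is carried through the endgame as a Me2NH adduct and the C8 methacrylate is put on late.
2. The ten-membered carbocycle is formed second, by ring-closing metathesis at C1=C2 of a seco diene followed by diimide saturation.
3. Key union: indium Barbier allylation forming C7–C8 between a 3-(bromomethyl)butenolide (fragment A: C2–C7, C11–C13, C15) and an aldehyde (fragment B: C8–C10, C1, C14); it sets C7 and C8 from C6.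
4. Fragment A: the butenolide ring is formed first, by Pd carbonylative lactonization of a (Z)-iodo allylic alcohol; C6 comes from Alpine-Borane reduction of an ynone built from an alkenyl iodide (carbomagnesiation of propargyl alcohol) and a Weinreb ynamide.
5. Fragment B: C10 comes from Johnson–Claisen chirality transfer starting from (S)-but-3-yn-2-ol.

Assumption: germacrane locants are used (C1–C10 ring, C11–C13 lactone carbons, C14 on C10, C15 on C4; TBS = tert-butyldimethylsilyl, TBDPS = tert-butyldiphenylsilyl), and the C11 configuration of the temporary Me2NH adducts and the E/Z geometry of C1=C2 in 28 are left unassigned because both are removed later.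

**Route**

Step 1
Reactants: 1 prop-2-yn-1-ol; 2 allylmagnesium bromide (2.5 equiv)
Product: 4 (2Z)-2-(iodomethylidene)pent-4-en-1-ol, via alkenylmagnesium alkoxide 3 (not isolated)
Conditions: CuI (10 mol %), Et2O, 0 °C → rt; then I2, THF, −78 → 0 °C; H2O work-up
Reagents that add atoms: iodine, II
Why: Hydroxyl-directed anti carbomagnesiation of the propargylic alkoxide (Duboudin-type) puts the allyl group on C4 and magnesium on C5 cis to the CH2O group, and iodinolysis with retention fixes the trisubstituted alkene geometry that becomes the ring C4=C5 bond.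

Step 2
Reactants: 4 (2Z)-2-(iodomethylidene)pent-4-en-1-ol
Product: 5 tert-butyl{[(2Z)-2-(iodomethylidene)pent-4-en-1-yl]oxy}diphenylsilane
Conditions: TBDPSCl, imidazole, DMF, rt
Reagents that add atoms: tert-butyl(chloro)diphenylsilane, CC(C)(C)[Si](Cl)(c1ccccc1)c1ccccc1
Why: Imidazole-promoted silyl ether formation masks the C15 hydroxyl as a TBDPS ether that tolerates the organolithium, hydride and Ph3PBr2 steps ahead.

Step 3
Reactants: 1 prop-2-yn-1-ol
Product: 6 tert-butyldimethyl(prop-2-yn-1-yloxy)silane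
Conditions: TBSCl, imidazole, CH2Cl2, 0 °C → rt
Reagents that add atoms: tert-butyl(chloro)dimethylsilane, CC(C)(C)[Si](C)(C)Cl
Why: Silyl ether formation protects the future C13 oxygen with a group that can later be exchanged for bromide while TBDPS ethers stay intact.

Step 4
Reactants: 6 tert-butyldimethyl(prop-2-yn-1-yloxy)silane
Product: 8 4-[(tert-butyldimethylsilyl)oxy]-N-methoxy-N-methylbut-2-ynamide, via lithium acetylide 7 (not isolated)
Conditions: n-BuLi, THF, −78 °C; then ClC(O)N(OMe)Me, −78 → 0 °C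
Reagents that add atoms: N-methoxy-N-methylcarbamoyl chloride, CON(C)C(Cl)=O
Why: Deprotonation of the terminal alkyne and C-acylation of the acetylide by the carbamoyl chloride gives the alkynyl Weinreb amide that supplies C6.

Step 5
Reactants: 5 tert-butyl{[(2Z)-2-(iodomethylidene)pent-4-en-1-yl]oxy}diphenylsilane; 8 4-[(tert-butyldimethylsilyl)oxy]-N-methoxy-N-methylbut-2-ynamide
Product: 10 (5Z)-1-[(tert-butyldimethylsilyl)oxy]-6-{[(tert-butyldiphenylsilyl)oxy]methyl}nona-5,8-dien-2-yn-4-one, via alkenyllithium 9 (not isolated)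
Conditions: 5, t-BuLi (2.1 equiv), Et2O, −78 °C; then 8, −78 °C; poured into cold 1 M HCl
Reagents that add atoms: none
Why: Iodine–lithium exchange keeps the alkene geometry and the alkenyllithium adds once to the Weinreb amide (Weinreb ketone synthesis), the cold acidic quench preventing conjugate addition of the released amine to the ynone.

Step 6
Reactants: 10 (5Z)-1-[(tert-butyldimethylsilyl)oxy]-6-{[(tert-butyldiphenylsilyl)oxy]methyl}nona-5,8-dien-2-yn-4-one
Product: 11 (4S,5Z)-1-[(tert-butyldimethylsilyl)oxy]-6-{[(tert-butyldiphenylsilyl)oxy]methyl}nona-5,8-dien-2-yn-4-ol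
Conditions: (S)-Alpine-Borane (B-isopinocampheyl-9-BBN from (−)-α-pinene, 2 equiv), neat, rt; then HOCH2CH2NH2, Et2O
Reagents that add atoms: none
Why: In the Midland reduction the slim alkynyl group is the small substituent in the cyclic hydride-transfer transition state, so the (−)-α-pinene-derived borane gives the (S)-propargylic alcohol, which is C6 of the target.

Step 7
Reactants: 11 (4S,5Z)-1-[(tert-butyldimethylsilyl)oxy]-6-{[(tert-butyldiphenylsilyl)oxy]methyl}nona-5,8-dien-2-yn-4-ol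
Product: 13 (2Z,4S,5Z)-1-[(tert-butyldimethylsilyl)oxy]-6-{[(tert-butyldiphenylsilyl)oxy]methyl}-2-iodonona-2,5,8-trien-4-ol, via cyclic alkenylaluminate 12 (not isolated)
Conditions: NaAlH2(OCH2CH2OMe)2, THF, −20 → 0 °C; then I2, THF, −78 °C; aq. KNaC4H4O6 work-up
Reagents that add atoms: iodine, II
Why: Alkoxide-directed trans-hydroalumination delivers hydride to C7 and aluminium to C11 in a five-membered alanate, and iodinolysis with retention gives the (Z)-iodo allylic alcohol, low temperature suppressing loss of the neighbouring silyloxy group.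

Step 8
Reactants: 13 (2Z,4S,5Z)-1-[(tert-butyldimethylsilyl)oxy]-6-{[(tert-butyldiphenylsilyl)oxy]methyl}-2-iodonona-2,5,8-trien-4-ol
Product: 14 (5S)-3-{[(tert-butyldimethylsilyl)oxy]methyl}-5-[(1Z)-2-{[(tert-butyldiphenylsilyl)oxy]methyl}penta-1,4-dien-1-yl]furan-2(5H)-one
Conditions: PdCl2(PPh3)2 (5 mol %), CO (1 atm), K2CO3, THF, rt
Reagents that add atoms: carbon monoxide, [C-]#[O+]
Why: Oxidative addition of the vinyl iodide, CO insertion and capture of the acylpalladium by the cis hydroxyl (carbonylative lactonization) form the butenolide without touching the C6 stereocentre.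

Step 9
Reactants: 14 (5S)-3-{[(tert-butyldimethylsilyl)oxy]methyl}-5-[(1Z)-2-{[(tert-butyldiphenylsilyl)oxy]methyl}penta-1,4-dien-1-yl]furan-2(5H)-one
Product: 15 (5S)-3-(bromomethyl)-5-[(1Z)-2-{[(tert-butyldiphenylsilyl)oxy]methyl}penta-1,4-dien-1-yl]furan-2(5H)-one
Conditions: Ph3PBr2, CH2Cl2, 0 °C → rt
Reagents that add atoms: dibromotriphenylphosphorane, BrP(Br)(c1ccccc1)(c1ccccc1)c1ccccc1
Why: Triphenylphosphine dibromide converts the primary allylic TBS ether directly into the bromide (Appel-type oxyphosphonium displacement) under neutral conditions, while the bulkier TBDPS ether is inert.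

Step 10
Reactants: 16 (2S)-but-3-yn-2-ol
Product: 18 (4S)-pent-2-yne-1,4-diol, via dilithium alkoxide acetylide 17 (not isolated)
Conditions: n-BuLi (2.2 equiv), THF, −78 → 0 °C; then (CH2O)n, rt; H2O work-up
Reagents that add atoms: formaldehyde (as paraformaldehyde), C=O
Why: The alkoxide–acetylide dianion is hydroxymethylated at carbon (acetylide addition to formaldehyde) without affecting the carbinol stereocentre.

Step 11
Reactants: 18 (4S)-pent-2-yne-1,4-diol
Product: 19 (2E,4S)-pent-2-ene-1,4-diol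
Conditions: LiAlH4, THF, 0 °C → reflux; H2O work-up
Reagents that add atoms: none
Why: Hydroxyl-directed trans-hydroalumination of the propargylic diol followed by protonolysis gives the (E)-alkene only.

Step 12
Reactants: 19 (2E,4S)-pent-2-ene-1,4-diol
Product: 20 (2S,3E)-5-[(tert-butyldiphenylsilyl)oxy]pent-3-en-2-ol
Conditions: TBDPSCl (1.05 equiv), imidazole, CH2Cl2, −20 °C
Reagents that add atoms: tert-butyl(chloro)diphenylsilane, CC(C)(C)[Si](Cl)(c1ccccc1)c1ccccc1
Why: The bulky silyl chloride silylates the primary allylic hydroxyl selectively over the secondary one.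

Step 13
Reactants: 20 (2S,3E)-5-[(tert-butyldiphenylsilyl)oxy]pent-3-en-2-ol; 21 1,1,1-trimethoxyethane (6 equiv)
Product: 23 methyl (3S,4E)-3-{[(tert-butyldiphenylsilyl)oxy]methyl}hex-4-enoate, via mixed ketene acetal 22 (not isolated)
Conditions: EtCO2H (10 mol %), xylenes, 135 °C, MeOH distilled off
Reagents that add atoms: none
Why: The Johnson–Claisen [3,3]-sigmatropic rearrangement runs through a chair with the methyl group equatorial, so the (S)-carbinol chirality is transferred suprafacially to the new C10 centre (3S here) and the new alkene is (E).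

Step 14
Reactants: 23 methyl (3S,4E)-3-{[(tert-butyldiphenylsilyl)oxy]methyl}hex-4-enoate
Product: 24 (3S,4E)-3-{[(tert-butyldiphenylsilyl)oxy]methyl}hex-4-enal
Conditions: i-Bu2AlH (1.1 equiv), CH2Cl2, −78 °C; MeOH then aq. KNaC4H4O6
Reagents that add atoms: none
Why: Half-reduction of the methyl ester at −78 °C stops at the aluminium hemiacetal and gives the aldehyde on work-up, and the β-stereocentre cannot epimerise.

Step 15
Reactants: 15 (5S)-3-(bromomethyl)-5-[(1Z)-2-{[(tert-butyldiphenylsilyl)oxy]methyl}penta-1,4-dien-1-yl]furan-2(5H)-one (fragment A); 24 (3S,4E)-3-{[(tert-butyldiphenylsilyl)oxy]methyl}hex-4-enal (fragment B)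
Product: 27 (4S,5S)-4-[(1R,3S,4E)-3-{[(tert-butyldiphenylsilyl)oxy]methyl}-1-hydroxyhex-4-en-1-yl]-5-[(1Z)-2-{[(tert-butyldiphenylsilyl)oxy]methyl}penta-1,4-dien-1-yl]-3-[(dimethylamino)methyl]oxolan-2-one, via allylindium dibromide 25 (not isolated), via methylene lactone alcohol 26 (not isolated)
Conditions: In powder, THF/H2O (3:1), rt; then Me2NH (40% aq.), rt
Reagents that add atoms: dimethylamine, CNC
Why: In this Barbier allylation the allylindium from 15 attacks the aldehyde through ring carbon C7 (SE2') in a Zimmerman–Traxler chair on the face anti to the C6 side chain, giving the 6,7-trans lactone and the 7,8-anti alcohol (7S,8R), and the aza-Michael addition of Me2NH then masks the new α-methylene lactone.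

Step 16
Reactants: 27 seco amine adduct (name as in step 15)
Product: 28 (3aS,4R,6S,10Z,11aS)-6,10-bis{[(tert-butyldiphenylsilyl)oxy]methyl}-3-[(dimethylamino)methyl]-4-hydroxy-3a,4,5,6,9,11a-hexahydrocyclodeca[b]furan-2(3H)-one
Conditions: TsOH·H2O (1.05 equiv), second-generation Grubbs catalyst RuCl2(=CHPh)(H2IMes)(PCy3) (15 mol %), 1,4-benzoquinone (20 mol %), CH2Cl2 (1 mM), 40 °C; then sat. aq. NaHCO3
Reagents that add atoms: none
Why: Ring-closing metathesis of the allyl and propenyl groups (propene lost) closes the ten-membered ring at C1=C2 without creating a stereocentre, the ammonium salt and the masked methylene lactone keeping the amine off ruthenium and preventing a competing six-membered ring closure onto C11=C13.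

Step 17
Reactants: 28 macrocyclic diene (name as in step 16)
Product: 29 (3aS,4R,6R,10Z,11aS)-6,10-bis{[(tert-butyldiphenylsilyl)oxy]methyl}-3-[(dimethylamino)methyl]-4-hydroxy-3a,4,5,6,7,8,9,11a-octahydrocyclodeca[b]furan-2(3H)-one
Conditions: 2-nitrobenzenesulfonohydrazide, Et3N, CH2Cl2, rt
Reagents that add atoms: none
Why: Diimide transfers H2 concertedly to the disubstituted C1=C2 bond much faster than to the trisubstituted C4=C5 bond and cannot hydrogenolyse the allylic lactone C–O bond.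

Step 18
Reactants: 29 macrocyclic alcohol (name as in step 17); 30 2-methylprop-2-enoyl chloride
Product: 31 (3aS,4R,6R,10Z,11aS)-6,10-bis{[(tert-butyldiphenylsilyl)oxy]methyl}-3-[(dimethylamino)methyl]-2-oxo-2,3,3a,4,5,6,7,8,9,11a-decahydrocyclodeca[b]furan-4-yl 2-methylprop-2-enoate
Conditions: Et3N, DMAP (cat.), CH2Cl2, 0 °C → rt
Reagents that add atoms: none
Why: DMAP-catalysed acylation of the secondary C8 hydroxyl by the acid chloride proceeds with retention at C8.

Step 19
Reactants: 31 methacrylate amine adduct (name as in step 18)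
Product: 33 (3aS,4R,6R,10Z,11aS)-6,10-bis{[(tert-butyldiphenylsilyl)oxy]methyl}-3-methylidene-2-oxo-2,3,3a,4,5,6,7,8,9,11a-decahydrocyclodeca[b]furan-4-yl 2-methylprop-2-enoate, via trimethylammonium iodide 32 (not isolated)
Conditions: CH3I, MeCN, rt; then sat. aq. NaHCO3, EtOAc, rt
Reagents that add atoms: none
Why: N-Methylation to the quaternary ammonium salt followed by bicarbonate-induced E1cB (Hofmann-type) elimination of trimethylamine regenerates the α-methylene lactone and removes the temporary C11 stereocentre.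

Step 20
Reactants: 33 bis-TBDPS ether (name as in step 19)
Product: 34 (3aS,4R,6R,10Z,11aS)-6,10-bis(hydroxymethyl)-3-methylidene-2-oxo-2,3,3a,4,5,6,7,8,9,11a-decahydrocyclodeca[b]furan-4-yl 2-methylprop-2-enoate (CNP0256084.5)
Conditions: HF·pyridine, pyridine/THF, 0 °C → rt
Reagents that add atoms: none
Why: Buffered fluoride desilylation cleaves both primary TBDPS ethers without harming the methacrylate or the α-methylene lactone.

**Compound list**

1 | prop-2-yn-1-ol | C#CCO | starting material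
2 | allylmagnesium bromide | C=CC[Mg]Br | starting material
3 | alkenylmagnesium alkoxide (Z)-BrMgCH=C(CH2CH=CH2)CH2OMgBr, formed in the flask | Br[Mg]/C=C(CO[Mg]Br)/CC=C | intermediate
4 | (2Z)-2-(iodomethylidene)pent-4-en-1-ol | I/C=C(CO)/CC=C | intermediate
5 | tert-butyl{[(2Z)-2-(iodomethylidene)pent-4-en-1-yl]oxy}diphenylsilane | I/C=C(CO[Si](c1ccccc1)(c1ccccc1)C(C)(C)C)/CC=C | intermediate
6 | tert-butyldimethyl(prop-2-yn-1-yloxy)silane | C#CCO[Si](C)(C)C(C)(C)C | intermediate
7 | lithium acetylide of 6, formed in the flask | [Li]C#CCO[Si](C)(C)C(C)(C)C | intermediate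
8 | 4-[(tert-butyldimethylsilyl)oxy]-N-methoxy-N-methylbut-2-ynamide | CON(C)C(=O)C#CCO[Si](C)(C)C(C)(C)C | intermediate
9 | alkenyllithium from 5 (Li in place of I, same geometry), formed in the flask | [Li]/C=C(CO[Si](c1ccccc1)(c1ccccc1)C(C)(C)C)/CC=C | intermediate
10 | (5Z)-1-[(tert-butyldimethylsilyl)oxy]-6-{[(tert-butyldiphenylsilyl)oxy]methyl}nona-5,8-dien-2-yn-4-one | C=CC/C(CO[Si](c1ccccc1)(c1ccccc1)C(C)(C)C)=C/C(=O)C#CCO[Si](C)(C)C(C)(C)C | intermediate
11 | (4S,5Z)-1-[(tert-butyldimethylsilyl)oxy]-6-{[(tert-butyldiphenylsilyl)oxy]methyl}nona-5,8-dien-2-yn-4-ol | C=CC/C(CO[Si](c1ccccc1)(c1ccccc1)C(C)(C)C)=C/[C@H](O)C#CCO[Si](C)(C)C(C)(C)C | intermediate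
12 | sodium cyclic alkenyl(alkoxy)bis(2-methoxyethoxy)aluminate (Al bound to O6 and C11), formed in the flask | [Na+].COCCO[Al-]1(OCCOC)O[C@@H](/C=C(CO[Si](c2ccccc2)(c2ccccc2)C(C)(C)C)/CC=C)C=C1CO[Si](C)(C)C(C)(C)C | intermediate
13 | (2Z,4S,5Z)-1-[(tert-butyldimethylsilyl)oxy]-6-{[(tert-butyldiphenylsilyl)oxy]methyl}-2-iodonona-2,5,8-trien-4-ol | C=CC/C(CO[Si](c1ccccc1)(c1ccccc1)C(C)(C)C)=C/[C@H](O)/C=C(/CO[Si](C)(C)C(C)(C)C)I | intermediate
14 | (5S)-3-{[(tert-butyldimethylsilyl)oxy]methyl}-5-[(1Z)-2-{[(tert-butyldiphenylsilyl)oxy]methyl}penta-1,4-dien-1-yl]furan-2(5H)-one | C=CC/C(CO[Si](c1ccccc1)(c1ccccc1)C(C)(C)C)=C/[C@@H]1OC(=O)C(CO[Si](C)(C)C(C)(C)C)=C1 | intermediate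
15 | (5S)-3-(bromomethyl)-5-[(1Z)-2-{[(tert-butyldiphenylsilyl)oxy]methyl}penta-1,4-dien-1-yl]furan-2(5H)-one (fragment A) | C=CC/C(CO[Si](c1ccccc1)(c1ccccc1)C(C)(C)C)=C/[C@@H]1OC(=O)C(CBr)=C1 | intermediate
16 | (2S)-but-3-yn-2-ol | C[C@H](O)C#C | starting material
17 | dilithium alkoxide acetylide of 16, formed in the flask | C[C@H](O[Li])C#C[Li] | intermediate
18 | (4S)-pent-2-yne-1,4-diol | C[C@H](O)C#CCO | intermediate
19 | (2E,4S)-pent-2-ene-1,4-diol | C[C@H](O)/C=C/CO | intermediate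
20 | (2S,3E)-5-[(tert-butyldiphenylsilyl)oxy]pent-3-en-2-ol | C[C@H](O)/C=C/CO[Si](c1ccccc1)(c1ccccc1)C(C)(C)C | intermediate
21 | 1,1,1-trimethoxyethane (trimethyl orthoacetate) | CC(OC)(OC)OC | starting material
22 | mixed ketene acetal tert-butyl({(2E,4S)-4-[(1-methoxyethenyl)oxy]pent-2-en-1-yl}oxy)diphenylsilane, formed in the flask | C=C(OC)O[C@@H](C)/C=C/CO[Si](c1ccccc1)(c1ccccc1)C(C)(C)C | intermediate
23 | methyl (3S,4E)-3-{[(tert-butyldiphenylsilyl)oxy]methyl}hex-4-enoate | COC(=O)C[C@H](CO[Si](c1ccccc1)(c1ccccc1)C(C)(C)C)/C=C/C | intermediate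
24 | (3S,4E)-3-{[(tert-butyldiphenylsilyl)oxy]methyl}hex-4-enal (fragment B) | O=CC[C@H](CO[Si](c1ccccc1)(c1ccccc1)C(C)(C)C)/C=C/C | intermediate
25 | allylindium dibromide from 15 (InBr2 in place of Br; drawn as the RInBr2 component of the sesquibromide), formed in the flask | Br[In](Br)CC1=C[C@H](/C=C(CO[Si](c2ccccc2)(c2ccccc2)C(C)(C)C)/CC=C)OC1=O | intermediate
26 | (4S,5S)-4-[(1R,3S,4E)-3-{[(tert-butyldiphenylsilyl)oxy]methyl}-1-hydroxyhex-4-en-1-yl]-5-[(1Z)-2-{[(tert-butyldiphenylsilyl)oxy]methyl}penta-1,4-dien-1-yl]-3-methylideneoxolan-2-one, formed in the flask | O[C@@H]([C@@H]1C(=C)C(=O)O[C@H]1/C=C(CO[Si](c2ccccc2)(c2ccccc2)C(C)(C)C)/CC=C)C[C@H](CO[Si](c1ccccc1)(c1ccccc1)C(C)(C)C)/C=C/C | intermediate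
27 | Me2NH adduct of 26: same skeleton with 3-[(dimethylamino)methyl] in place of 3-methylidene (ring C3 = C11 unassigned) | O[C@@H]([C@@H]1C(CN(C)C)C(=O)O[C@H]1/C=C(CO[Si](c2ccccc2)(c2ccccc2)C(C)(C)C)/CC=C)C[C@H](CO[Si](c1ccccc1)(c1ccccc1)C(C)(C)C)/C=C/C | intermediate
28 | (3aS,4R,6S,10Z,11aS)-6,10-bis{[(tert-butyldiphenylsilyl)oxy]methyl}-3-[(dimethylamino)methyl]-4-hydroxy-3a,4,5,6,9,11a-hexahydrocyclodeca[b]furan-2(3H)-one (7E/7Z mixture; C3 unassigned) | O[C@@H]1C[C@H](CO[Si](c3ccccc3)(c3ccccc3)C(C)(C)C)C=CC/C(CO[Si](c3ccccc3)(c3ccccc3)C(C)(C)C)=C/[C@@H]2OC(=O)C(CN(C)C)[C@H]21 | intermediate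
29 | (3aS,4R,6R,10Z,11aS)-6,10-bis{[(tert-butyldiphenylsilyl)oxy]methyl}-3-[(dimethylamino)methyl]-4-hydroxy-3a,4,5,6,7,8,9,11a-octahydrocyclodeca[b]furan-2(3H)-one (C3 unassigned) | O[C@@H]1C[C@H](CO[Si](c3ccccc3)(c3ccccc3)C(C)(C)C)CCC/C(CO[Si](c3ccccc3)(c3ccccc3)C(C)(C)C)=C/[C@@H]2OC(=O)C(CN(C)C)[C@H]21 | intermediate
30 | 2-methylprop-2-enoyl chloride (methacryloyl chloride) | C=C(C)C(Cl)=O | starting material
31 | (3aS,4R,6R,10Z,11aS)-6,10-bis{[(tert-butyldiphenylsilyl)oxy]methyl}-3-[(dimethylamino)methyl]-2-oxo-2,3,3a,4,5,6,7,8,9,11a-decahydrocyclodeca[b]furan-4-yl 2-methylprop-2-enoate (C3 unassigned) | C=C(C)C(=O)O[C@@H]1C[C@H](CO[Si](c3ccccc3)(c3ccccc3)C(C)(C)C)CCC/C(CO[Si](c3ccccc3)(c3ccccc3)C(C)(C)C)=C/[C@@H]2OC(=O)C(CN(C)C)[C@H]21 | intermediate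
32 | N-methyl quaternary ammonium iodide of 31, formed in the flask | C=C(C)C(=O)O[C@@H]1C[C@H](CO[Si](c3ccccc3)(c3ccccc3)C(C)(C)C)CCC/C(CO[Si](c3ccccc3)(c3ccccc3)C(C)(C)C)=C/[C@@H]2OC(=O)C(C[N+](C)(C)C)[C@H]21.[I-] | intermediate
33 | (3aS,4R,6R,10Z,11aS)-6,10-bis{[(tert-butyldiphenylsilyl)oxy]methyl}-3-methylidene-2-oxo-2,3,3a,4,5,6,7,8,9,11a-decahydrocyclodeca[b]furan-4-yl 2-methylprop-2-enoate | C=C(C)C(=O)O[C@@H]1C[C@H](CO[Si](c3ccccc3)(c3ccccc3)C(C)(C)C)CCC/C(CO[Si](c3ccccc3)(c3ccccc3)C(C)(C)C)=C/[C@@H]2OC(=O)C(=C)[C@H]21 | intermediate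
34 | (3aS,4R,6R,10Z,11aS)-6,10-bis(hydroxymethyl)-3-methylidene-2-oxo-2,3,3a,4,5,6,7,8,9,11a-decahydrocyclodeca[b]furan-4-yl 2-methylprop-2-enoate (germacrane: 6S,7S,8R,10R) | C=C(C)C(=O)O[C@@H]1C[C@H](CO)CCC/C(CO)=C/[C@@H]2OC(=O)C(=C)[C@H]21 | target

**Step count**

Total step count: 20.
Longest linear sequence: 13 steps (1, 2, 5–9, 15–20; the line through 3 and 4 is equally long), that is 13 of 20.

**Three steps most likely to fail, with fallbacks**

Step 16, ring-closing metathesis to the strained ten-membered ring. If 27 gives dimers or no ring, the order of the two C–C bond formations is reversed. Setting out from 14 and 24, cross-metathesis of the allyl group of 14 with the propenyl group of 24 (24 in excess, second-generation Grubbs catalyst RuCl2(=CHPh)(H2IMes)(PCy3)) gives the linked dienal F1. Diimide from KO2CN=NCO2K/AcOH, which is compatible with the aldehyde, saturates the new C1=C2 bond to the saturated aldehyde F2. Ph3PBr2 then turns the TBS ether into the bromo aldehyde F3. An intramolecular Barbier allylation at high dilution (In powder in THF/H2O, or CrCl2 in THF) closes the ring through C7–C8 to the macrocyclic hydroxy methylene lactone F4. Acylation of F4 with 30 comes back to the route at 33.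

Step 15, Barbier union and the C8 configuration. If the chair preference is low or the syn (8S) adduct dominates, C8 is set by inversion instead of by the allylation. From 15 and 24 the 8-epimeric seco amine adduct F5 is taken through the same metathesis and diimide reactions to the 8-epimeric macrocyclic diene F6 and the 8-epimeric macrocyclic alcohol F7. Mitsunobu esterification of F7 with methacrylic acid (PPh3, DIAD, toluene, 0 °C) then installs the ester with inversion at C8 and comes back to the route at 31.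

Step 6, Alpine-Borane reduction of a hindered cross-conjugated ynone. If the reduction is slow (dehydroboration of the reagent would then release 9-BBN, which attacks the terminal alkene) or poorly selective, C6 is made by asymmetric C–C bond formation instead. From 5, t-BuLi then DMF gives the (Z)-enal F8. Me2Zn/ProPhenol-catalysed addition of alkyne 6 to F8 (the ligand enantiomer that gives the (S)-carbinol, toluene, 0 °C) gives 11 directly, where the fallback comes back to the route.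

Further compounds
F1 | step 16 | (3S,7Z)-3,7-bis{[(tert-butyldiphenylsilyl)oxy]methyl}-8-[(2S)-4-{[(tert-butyldimethylsilyl)oxy]methyl}-5-oxo-2,5-dihydrofuran-2-yl]octa-4,7-dienal (4E/4Z mixture) | O=CC[C@H](CO[Si](c1ccccc1)(c1ccccc1)C(C)(C)C)C=CC/C(CO[Si](c1ccccc1)(c1ccccc1)C(C)(C)C)=C/[C@@H]1OC(=O)C(CO[Si](C)(C)C(C)(C)C)=C1
F2 | step 16 | (3R,7Z)-3,7-bis{[(tert-butyldiphenylsilyl)oxy]methyl}-8-[(2S)-4-{[(tert-butyldimethylsilyl)oxy]methyl}-5-oxo-2,5-dihydrofuran-2-yl]oct-7-enal | O=CC[C@H](CO[Si](c1ccccc1)(c1ccccc1)C(C)(C)C)CCC/C(CO[Si](c1ccccc1)(c1ccccc1)C(C)(C)C)=C/[C@@H]1OC(=O)C(CO[Si](C)(C)C(C)(C)C)=C1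
F3 | step 16 | (3R,7Z)-8-[(2S)-4-(bromomethyl)-5-oxo-2,5-dihydrofuran-2-yl]-3,7-bis{[(tert-butyldiphenylsilyl)oxy]methyl}oct-7-enal | O=CC[C@H](CO[Si](c1ccccc1)(c1ccccc1)C(C)(C)C)CCC/C(CO[Si](c1ccccc1)(c1ccccc1)C(C)(C)C)=C/[C@@H]1OC(=O)C(CBr)=C1
F4 | step 16 | (3aS,4R,6R,10Z,11aS)-6,10-bis{[(tert-butyldiphenylsilyl)oxy]methyl}-4-hydroxy-3-methylidene-3a,4,5,6,7,8,9,11a-octahydrocyclodeca[b]furan-2(3H)-one | O[C@@H]1C[C@H](CO[Si](c3ccccc3)(c3ccccc3)C(C)(C)C)CCC/C(CO[Si](c3ccccc3)(c3ccccc3)C(C)(C)C)=C/[C@@H]2OC(=O)C(=C)[C@H]21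
F5 | step 15 | 8-epimer of 27: (4S,5S)-4-[(1S,3S,4E)-3-{[(tert-butyldiphenylsilyl)oxy]methyl}-1-hydroxyhex-4-en-1-yl]-5-[(1Z)-2-{[(tert-butyldiphenylsilyl)oxy]methyl}penta-1,4-dien-1-yl]-3-[(dimethylamino)methyl]oxolan-2-one | O[C@H]([C@@H]1C(CN(C)C)C(=O)O[C@H]1/C=C(CO[Si](c2ccccc2)(c2ccccc2)C(C)(C)C)/CC=C)C[C@H](CO[Si](c1ccccc1)(c1ccccc1)C(C)(C)C)/C=C/C
F6 | step 15 | 8-epimer of 28: (3aS,4S,6S,10Z,11aS)-6,10-bis{[(tert-butyldiphenylsilyl)oxy]methyl}-3-[(dimethylamino)methyl]-4-hydroxy-3a,4,5,6,9,11a-hexahydrocyclodeca[b]furan-2(3H)-one | O[C@H]1C[C@H](CO[Si](c3ccccc3)(c3ccccc3)C(C)(C)C)C=CC/C(CO[Si](c3ccccc3)(c3ccccc3)C(C)(C)C)=C/[C@@H]2OC(=O)C(CN(C)C)[C@H]21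
F7 | step 15 | 8-epimer of 29: (3aS,4S,6R,10Z,11aS)-6,10-bis{[(tert-butyldiphenylsilyl)oxy]methyl}-3-[(dimethylamino)methyl]-4-hydroxy-3a,4,5,6,7,8,9,11a-octahydrocyclodeca[b]furan-2(3H)-one | O[C@H]1C[C@H](CO[Si](c3ccccc3)(c3ccccc3)C(C)(C)C)CCC/C(CO[Si](c3ccccc3)(c3ccccc3)C(C)(C)C)=C/[C@@H]2OC(=O)C(CN(C)C)[C@H]21
F8 | step 6 | (2Z)-3-{[(tert-butyldiphenylsilyl)oxy]methyl}hexa-2,5-dienal | C=CC/C(CO[Si](c1ccccc1)(c1ccccc1)C(C)(C)C)=C/C=O
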